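Locants (bourbonane numbering, used for every intermediate): ring B (four-membered) C1(H)–C5(H)–C6(O)–C10(CH3); ring A C1–C2(OAc)–C3–C4(CH3)(OH)–C5; ring C C6–C7–C8(OTig)–C9–C10; lactone ring D C6–O–C12(=O)–C11(C13H2OAc)=C7.
Retrosynthesis: esters and silyl ether last; ring D by olefination C7=C11 from an O-6 phosphonoacrylate; ring C by Dieckmann closure C7–C8; ring B by contraction of a five-membered ring F (C1, C5, C6, C7, C10); the C2 oxygen by Baeyer–Villiger opening of a six-membered ring E (C1, C2, Cx, C8, C9, C10); rings A and F by cutting C1–C5 and C2–C3.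
Forward: a Diels–Alder reaction gives ring E as a cyclohexenone with quaternary C10; one palladium–trimethylenemethane (TMM) step adds rings F and A; ring E is cleaved (its carbonyl carbon Cx later leaves as CO2), ring F contracts to ring B while ring C closes, and ring D is annulated last.
Enabling feature: C1 is bonded to C2, C5 and C10, and C2, C4 and C9 lie on one face of ring B while H-1, H-5, the C10 methyl and O-6 lie on the other. An all-cis tricycle in which rings A, E and F share C1 has exactly this pattern, so a two-atom tether on C10 (C7, C6) can deliver the C3–C4–C5 unit across the enone bond C1=C2.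
Stereochemistry: C10 from the catalyst in step 1; C1, C5 and C2 from the tether in step 5; C4 and C8 by attack on convex faces; C6 by delivery of C7 from O-2; C2 is then inverted by a Mitsunobu reaction.

Key step: step 5

Remark: the carbinol centres of 5, 9 and 10 and C8 of 18 form as epimer mixtures that converge in the next step and are left undefined in the SMILES; 24 is assumed to be purchasable (otherwise it is made by hydrolysis of its commercial ethyl ester).

Step 1
Reactants: 1 (E)-3-(tert-butyldimethylsilyloxy)-N,N-dimethylbuta-1,3-dien-1-amine; 2 2-methylprop-2-enal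
Product: 4 (R)-1-methyl-4-oxocyclohex-2-ene-1-carbaldehyde, via endo cycloadduct 3 (not isolated)
Conditions: [Cr(salen)]SbF6 (5 mol %; salen = dianion of trans-N,N'-bis(3,5-di-tert-butylsalicylidene)cyclohexane-1,2-diamine, whichever enantiomer leads to (R)-4), 4 Å MS, CH2Cl2, −40 °C; then AcCl, −78 °C
Reagents that add atoms: none
Why: Catalytic asymmetric Diels–Alder reaction in which the Lewis acidic complex of trivalent chromium binds the enal and shields one face, setting quaternary C10 (the sense of induction is to be established on the first run), followed by N-acylation, loss of the amide and desilylation to the enone.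

Step 2
Reactants: 4 (R)-1-methyl-4-oxocyclohex-2-ene-1-carbaldehyde
Product: 6 (R)-4-acetyl-4-methylcyclohex-2-en-1-one, via bromomagnesium alkoxide 5 (not isolated)
Conditions: MeMgBr (1.05 equiv), THF, −78 °C; then 1,1'-(azodicarbonyl)dipiperidine, 0 °C to rt; H2O
Reagents that add atoms: methylmagnesium bromide, C[Mg]Br
Why: Grignard addition to the aldehyde, which should be much faster than attack on the enone at −78 °C, followed by Mukaiyama oxidation of the magnesium alkoxide by hydride transfer to the azo compound; C10 is untouched.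

Step 3
Reactants: 7 2-[(trimethylsilyl)methyl]prop-2-en-1-ol
Product: 8 2-[(trimethylsilyl)methyl]prop-2-enal
Conditions: MnO2 (activated), CH2Cl2, rt
Reagents that add atoms: none
Why: Chemoselective oxidation of an allylic alcohol on manganese dioxide, which leaves the allylsilane intact.

Step 4
Reactants: 6 (R)-4-acetyl-4-methylcyclohex-2-en-1-one; 8 2-[(trimethylsilyl)methyl]prop-2-enal
Product: 10 methyl 1-[(1R)-1-methyl-4-oxocyclohex-2-en-1-yl]-1-oxo-4-[(trimethylsilyl)methyl]pent-4-en-3-yl carbonate, via lithium aldolate 9 (not isolated)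
Conditions: LDA (1.05 equiv), THF, −78 °C; 8; then ClCO2Me, −78 to 0 °C
Reagents that add atoms: methyl chloroformate, COC(=O)Cl
Why: Kinetic deprotonation should occur at the unhindered acetyl CH3 and not at the ring CH2 next to the enone carbonyl, the enolate adds to the aldehyde (aldol addition) and the aldolate is O-acylated in the same flask, giving the TMM precursor with the C10–C7–C6–C5 tether.

Step 5
Reactants: 10 methyl 1-[(1R)-1-methyl-4-oxocyclohex-2-en-1-yl]-1-oxo-4-[(trimethylsilyl)methyl]pent-4-en-3-yl carbonate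
Product: 11 all-cis tricyclic diketone (rings A/E/F fused at C1; 4-methylene; 7-oxo; Cx-oxo; 10-methyl)
Conditions: Pd(OAc)2 (5 mol %), P(OiPr)3 (30 mol %), THF, 65 °C
Reagents that add atoms: none
Why: Zerovalent palladium formed in situ ionizes the allylic carbonate, the methoxide released on decarboxylation removes the silyl group, and the zwitterionic TMM–Pd complex adds through its substituted terminus C5 to the enone β-carbon C1, after which the enolate carbon C2 closes onto the π-allyl terminus C3 (formal (3+2) cycloaddition; closest known type: intramolecular Pd-catalysed TMM cycloaddition of tethered enones to bicyclo[3.3.0]octanes). Ring F (C1, C5, C6, C7, C10) closes by 5-exo-trig conjugate addition and ring A (C1–C5) by 5-exo attack of the enolate on the allyl terminus, so C1–C5 and C2–C3 form in one operation. C1 and C5 are set by the two-atom tether on quaternary C10, because ring F can only be cis-fused to ring E, which puts H-1 on the face of the C10 methyl; C2 is set because the enolate can reach the allyl unit only on the face to which C5 was delivered, giving the all-cis tricycle. The step needs attack at C1 of the ring enone and not at the non-conjugated side-chain ketone, bond formation through C5 and not through a methylene terminus (which would give a seven-membered ring), and ring closure faster than enolate protonation or β-hydride loss; the short tether and aprotic neutral conditions should secure these.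

Step 6
Reactants: 11 all-cis tricyclic diketone (rings A/E/F fused at C1; 4-methylene; 7-oxo; Cx-oxo; 10-methyl)
Product: 12 4-hydroxy-4-methyl tricyclic diketone (4-OH cis to H-5)
Conditions: Co(acac)2 (20 mol %), PhSiH3, O2 (1 atm), THF/i-PrOH, rt
Reagents that add atoms: dioxygen, O=O
Why: Mukaiyama hydration: hydrogen-atom transfer from a cobalt hydride (catalyst of divalent cobalt) gives the tertiary C4 radical, which is trapped by O2 on the convex face of the bowl-shaped tricycle, so OH is cis to H-5 and the new methyl C15 is endo.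

Step 7
Reactants: 12 4-hydroxy-4-methyl tricyclic diketone (4-OH cis to H-5)
Product: 13 4-O-triethylsilyl tricyclic diketone
Conditions: TESOTf, 2,6-lutidine, CH2Cl2, −78 to 0 °C
Reagents that add atoms: triethylsilyl trifluoromethanesulfonate, CC[Si](CC)(CC)OS(=O)(=O)C(F)(F)F
Why: Silylation of the tertiary alcohol with a silyl triflate masks O-4 so that O-6 is the only free tertiary hydroxyl when it must be acylated in step 15.

Step 8
Reactants: 13 4-O-triethylsilyl tricyclic diketone
Product: 14 ε-lactone ketone (O inserted between Cx and C2; 7-oxo; 4-OTES)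
Conditions: mCPBA, NaHCO3, CH2Cl2, 0 °C
Reagents that add atoms: 3-chloroperbenzoic acid, OOC(=O)c1cccc(Cl)c1
Why: Baeyer–Villiger oxidation: the six-membered ketone should add peracid faster than the five-membered ketone flanked by quaternary C10, and the methine C2 migrates with retention, placing oxygen on C2 (endo) and turning Cx into a carboxyl carbon on C8.

Step 9
Reactants: 14 ε-lactone ketone (O inserted between Cx and C2; 7-oxo; 4-OTES)
Product: 15 ε-lactone 6,7-dione (4-OTES)
Conditions: SeO2, pyridine (0.2 equiv), 1,4-dioxane/H2O, 90 °C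
Reagents that add atoms: selenium dioxide, O=[Se]=O
Why: Riley oxidation of the only ketone α-methylene (C6; C10 is quaternary and the lactone α-CH2 is far less reactive) gives the ring F 1,2-diketone.

Step 10
Reactants: 15 ε-lactone 6,7-dione (4-OTES)
Product: 18 ring B/C β-keto allyl ester (6-OH; 7-oxo; 8-allyloxycarbonyl; 2-endo-OH; 4-OTES), via seco allyl ester alkoxide 16 (not isolated), via bridged lactone alkoxide 17 (not isolated)
Conditions: NaH (2.5 equiv), allyl alcohol (5 equiv), THF, 0 to 40 °C; then AcOH
Reagents that add atoms: allyl alcohol, C=CCO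
Why: Proposed new method: allyloxide first opens the strained ε-lactone, the freed C2 alkoxide sits above ring F, adds to the 1,2-diketone as a five-membered hemiketal and triggers a benzilic ester rearrangement (1,2-shift of C10 or C5) that contracts ring F to ring B and ties the acyl carbon C7 to O-2, so C7 must lie on the C2/C9 face and the C6 oxygen on the methyl face; deprotonation at C8 then closes ring C by Dieckmann acylation on C7 with release of O-2, the enolizable β-keto ester being the thermodynamic sink; closest known types are the alkoxide-induced benzilic ester rearrangement with ring contraction of cyclic 1,2-diketones and the Dieckmann cyclization.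

Step 11
Reactants: 18 ring B/C β-keto allyl ester (6-OH; 7-oxo; 8-allyloxycarbonyl; 2-endo-OH; 4-OTES)
Product: 19 6-hydroxy-7-ketone 2-endo-ol (4-OTES)
Conditions: Pd(PPh3)4 (5 mol %), morpholine, THF, rt
Reagents that add atoms: none
Why: Tsuji–Trost deallylation: zerovalent palladium forms the π-allyl complex, the β-keto carboxylate loses CO2 (Cx) and morpholine takes the allyl group, under neutral conditions that should spare the 1-hydroxycyclobutyl ketone.

Step 12
Reactants: 19 6-hydroxy-7-ketone 2-endo-ol (4-OTES)
Product: 20 2-exo-acetate 6-hydroxy-7-ketone (4-OTES)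
Conditions: PPh3, DIAD, AcOH, toluene, 0 °C to rt
Reagents that add atoms: acetic acid, CC(=O)O
Why: Mitsunobu reaction on the only secondary alcohol: acetate displaces the oxyphosphonium group by SN2 from the open convex face, inverting C2 to the exo acetate of the target.

Step 13
Reactants: 20 2-exo-acetate 6-hydroxy-7-ketone (4-OTES)
Product: 22 6,8-dihydroxy-7-ketone (8-OH cis to the C10 methyl), via bis-silyl enol ether 21 (not isolated)
Conditions: TMSOTf, Et3N, CH2Cl2, 0 °C; then mCPBA, NaHCO3, −20 °C; then citric acid, MeOH/H2O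
Reagents that add atoms: 3-chloroperbenzoic acid, OOC(=O)c1cccc(Cl)c1
Why: Rubottom oxidation: soft enolization can only go toward C8 because C6 is quaternary (O-6 is silylated in passing), and epoxidation of the enol ether on the face of ring C turned away from ring B should place the C8 oxygen cis to the C10 methyl and O-6.

Step 14
Reactants: 22 6,8-dihydroxy-7-ketone (8-OH cis to the C10 methyl)
Product: 23 8-O-tigloyl ester
Conditions: (E)-2-methylbut-2-enoyl chloride, pyridine, DMAP (cat.), CH2Cl2, 0 °C
Reagents that add atoms: (E)-2-methylbut-2-enoyl chloride, C/C=C(\C)C(=O)Cl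
Why: Acylation of the only secondary hydroxyl; the hindered tertiary O-6 hydroxyl should not react under these conditions.

Step 15
Reactants: 23 8-O-tigloyl ester; 24 2-(diethoxyphosphoryl)prop-2-enoic acid
Product: 25 6-O-[2-(diethoxyphosphoryl)acryloyl] ester
Conditions: DCC, DMAP (cat.), CH2Cl2, 0 °C to rt
Reagents that add atoms: none
Why: Steglich esterification of the one remaining free hydroxyl (tertiary O-6) attaches C11, C12 and C13 and caps the α-ketol against acyloin rearrangement.

Step 16
Reactants: 25 6-O-[2-(diethoxyphosphoryl)acryloyl] ester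
Product: 26 4-O-triethylsilyl ether of the target
Conditions: CsOAc, 18-crown-6, MeCN, rt
Reagents that add atoms: cesium acetate, CC(=O)[O-].[Cs+]
Why: Michael-initiated Horner–Wadsworth–Emmons ring closure: acetate adds to the α-phosphonoacrylate at C13 and the phosphonate carbanion at C11 olefinates the adjacent C7 ketone in a five-membered transition state, giving the butenolide with the acetoxymethyl group in place.

Step 17
Reactants: 26 4-O-triethylsilyl ether of the target
Product: 27 target CNP0210373.1
Conditions: HF·pyridine, pyridine, THF, 0 °C to rt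
Reagents that add atoms: none
Why: Buffered fluoride cleavage of the tertiary triethylsilyl ether, under conditions that should leave the three esters and the butenolide untouched.

Compound list
1 | (E)-3-(tert-butyldimethylsilyloxy)-N,N-dimethylbuta-1,3-dien-1-amine | CN(C)/C=C/C(=C)O[Si](C)(C)C(C)(C)C | starting material
2 | 2-methylprop-2-enal | CC(=C)C=O | starting material
3 | (1R,2S)-2-(dimethylamino)-1-methyl-4-(tert-butyldimethylsilyloxy)cyclohex-3-ene-1-carbaldehyde (endo cycloadduct) | O=C[C@]1(C)CCC(O[Si](C)(C)C(C)(C)C)=C[C@@H]1N(C)C | intermediate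
4 | (R)-1-methyl-4-oxocyclohex-2-ene-1-carbaldehyde | O=C[C@]1(C)CCC(=O)C=C1 | intermediate
5 | bromomagnesium 1-[(1R)-1-methyl-4-oxocyclohex-2-en-1-yl]ethanolate | CC(O[Mg]Br)[C@]1(C)CCC(=O)C=C1 | intermediate
6 | (R)-4-acetyl-4-methylcyclohex-2-en-1-one | CC(=O)[C@]1(C)CCC(=O)C=C1 | intermediate
7 | 2-[(trimethylsilyl)methyl]prop-2-en-1-ol | C[Si](C)(C)CC(=C)CO | starting material
8 | 2-[(trimethylsilyl)methyl]prop-2-enal | C[Si](C)(C)CC(=C)C=O | intermediate
9 | lithium 1-[(1R)-1-methyl-4-oxocyclohex-2-en-1-yl]-1-oxo-4-[(trimethylsilyl)methyl]pent-4-en-3-olate | [Li]OC(CC(=O)[C@]1(C)CCC(=O)C=C1)C(=C)C[Si](C)(C)C | intermediate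
10 | methyl 1-[(1R)-1-methyl-4-oxocyclohex-2-en-1-yl]-1-oxo-4-[(trimethylsilyl)methyl]pent-4-en-3-yl carbonate | COC(=O)OC(CC(=O)[C@]1(C)CCC(=O)C=C1)C(=C)C[Si](C)(C)C | intermediate
11 | all-cis tricyclic diketone: ring A C1–C2–C3–C4(=C15H2)–C5; ring F C1–C5–C6H2–C7(=O)–C10; ring E C1–C2–Cx(=O)–C8H2–C9H2–C10; CH3 on C10; H-1, H-2, H-5 on the face of that CH3 | O=C1CC[C@@]2(C)C(=O)C[C@H]3C(=C)C[C@@H]1[C@@H]23 | intermediate
12 | 4-hydroxy-4-methyl tricyclic diketone (11 with C4(CH3)(OH); OH cis to H-5) | O=C1CC[C@@]2(C)C(=O)C[C@H]3[C@](C)(O)C[C@@H]1[C@@H]23 | intermediate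
13 | 4-O-triethylsilyl tricyclic diketone | O=C1CC[C@@]2(C)C(=O)C[C@H]3[C@](C)(O[Si](CC)(CC)CC)C[C@@H]1[C@@H]23 | intermediate
14 | ε-lactone ketone (ring E with O between Cx and C2, O on C2 endo; 7-oxo; 4-OTES) | O=C1CC[C@@]2(C)C(=O)C[C@H]3[C@](C)(O[Si](CC)(CC)CC)C[C@@H](O1)[C@@H]23 | intermediate
15 | ε-lactone 6,7-dione (4-OTES) | O=C1CC[C@@]2(C)C(=O)C(=O)[C@H]3[C@](C)(O[Si](CC)(CC)CC)C[C@@H](O1)[C@@H]23 | intermediate
16 | seco allyl ester alkoxide (sodium salt; ring E opened, C2–O(−), ring F dione) | C=CCOC(=O)CC[C@@]1(C)C(=O)C(=O)[C@H]2[C@](C)(O[Si](CC)(CC)CC)C[C@@H]([O-])[C@@H]12.[Na+] | intermediate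
17 | bridged lactone alkoxide (sodium salt; ring B formed, C7(=O)–O–C2 lactone, C6–O(−)) | C=CCOC(=O)CC[C@]1(C)[C@@H]2[C@@H]3OC(=O)[C@@]1([O-])[C@H]2[C@](C)(O[Si](CC)(CC)CC)C3.[Na+] | intermediate
18 | ring B/C β-keto allyl ester (6-OH on the methyl face; 7-oxo; 8-allyloxycarbonyl; 2-endo-OH; 4-OTES) | C=CCOC(=O)C1C[C@]2(C)[C@@H]3[C@H](O)C[C@@](C)(O[Si](CC)(CC)CC)[C@@H]3[C@]2(O)C1=O | intermediate
19 | 6-hydroxy-7-ketone 2-endo-ol (rings A/B/C; 4-OTES) | O=C1CC[C@]2(C)[C@@H]3[C@H](O)C[C@@](C)(O[Si](CC)(CC)CC)[C@@H]3[C@]12O | intermediate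
20 | 2-exo-acetate 6-hydroxy-7-ketone (4-OTES) | O=C1CC[C@]2(C)[C@@H]3[C@@H](OC(C)=O)C[C@@](C)(O[Si](CC)(CC)CC)[C@@H]3[C@]12O | intermediate
21 | bis-trimethylsilyl derivative (C7=C8 enol ether; 6-O-silyl) | C[Si](C)(C)OC1=CC[C@]2(C)[C@@H]3[C@@H](OC(C)=O)C[C@@](C)(O[Si](CC)(CC)CC)[C@@H]3[C@]12O[Si](C)(C)C | intermediate
22 | 6,8-dihydroxy-7-ketone (8-OH cis to the C10 methyl and O-6) | O=C1[C@@H](O)C[C@]2(C)[C@@H]3[C@@H](OC(C)=O)C[C@@](C)(O[Si](CC)(CC)CC)[C@@H]3[C@]12O | intermediate
23 | 8-O-tigloyl ester (6-OH free) | O=C1[C@@H](OC(=O)/C(C)=C/C)C[C@]2(C)[C@@H]3[C@@H](OC(C)=O)C[C@@](C)(O[Si](CC)(CC)CC)[C@@H]3[C@]12O | intermediate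
24 | 2-(diethoxyphosphoryl)prop-2-enoic acid | C=C(C(=O)O)P(=O)(OCC)OCC | starting material
25 | 6-O-[2-(diethoxyphosphoryl)acryloyl] ester | O=C1[C@@H](OC(=O)/C(C)=C/C)C[C@]2(C)[C@@H]3[C@@H](OC(C)=O)C[C@@](C)(O[Si](CC)(CC)CC)[C@@H]3[C@]12OC(=O)C(=C)P(=O)(OCC)OCC | intermediate
26 | 4-O-triethylsilyl ether of the target | C/C=C(\C)C(=O)O[C@H]1C[C@]2(C)[C@@H]3[C@@H](OC(C)=O)C[C@@](C)(O[Si](CC)(CC)CC)[C@@H]3[C@@]23OC(=O)C(COC(C)=O)=C13 | intermediate
27 | CNP0210373.1 (2,13-diacetoxy-4-hydroxy-8-tigloyloxy lactone) | C/C=C(\C)C(=O)O[C@H]1C[C@]2(C)[C@@H]3[C@@H](OC(C)=O)C[C@@](C)(O)[C@@H]3[C@@]23OC(=O)C(COC(C)=O)=C13 | target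

Total step count: 17. Longest linear sequence: 16 steps (steps 1, 2 and 4 to 17; step 3 is a one-step side branch).

Steps most likely to fail

Step 10 (Proposed new method). Allyloxide may attack the 1,2-diketone before the lactone is opened; rearrangement would then start from the convex face, put C7 on the wrong face of ring B and block closure of ring C. Aldol addition of the C8 enolate to the diketone may also compete. The fallback uses known chemistry, sets out from 15 and returns at 18. Condensation of 15 with p-toluenesulfonyl hydrazide at the less hindered C6 carbonyl should give the monotosylhydrazone F1. Triethylamine should expel sulfinate (Bamford–Stevens type) to give the α-diazo ketone F2. Photochemical Wolff rearrangement in methanol should contract ring F to the ring B methyl ester F3 (C6–H, C7 as CO2Me). NaH/allyl alcohol should then open the ε-lactone and close ring C by Dieckmann acylation on the C7 ester, the C6 epimers equilibrating through the ester enolate, to give the β-keto allyl ester lacking the C6 oxygen F4. The trianion of F4 (LDA, 3.3 equiv) should be hydroxylated at the γ-carbon C6 with 2-(phenylsulfonyl)-3-phenyloxaziridine from the only open face to give 18.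

Step 8. Chemoselectivity may be lost: the peracid may oxidize the five-membered ketone with migration of quaternary C10, or both ketones. The fallback inserts nitrogen first, sets out from 13 and returns at 14. Hydroxylamine should condense only with the less hindered six-membered ketone to give the oxime F5 (OH anti to C2). Beckmann rearrangement (TsCl, pyridine) should move C2 with retention and give the ε-lactam F6. N-nitrosation (N2O4, NaOAc) should give the N-nitroso lactam F7, whose thermal nitrosoamide rearrangement in toluene should expel N2 and return the ε-lactone 14 with retention at C2.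

Step 16. Acetate may be too weak a Michael donor, so that the olefination does not start or the phosphonoacrylate oligomerizes. The fallback sets out from 23 and returns at 26. Acryloyl chloride (i-Pr2NEt, DMAP) should give the O-6 acrylate F8. An intramolecular Morita–Baylis–Hillman reaction (PMe3, t-BuOH/THF) should close ring D as the α-methylene β-hydroxy lactone F9. SOCl2/pyridine should give the rearranged allylic chloride F10 by SN2' substitution. CsOAc in DMF should then displace chloride to give 26.

Further compounds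
F1 | step 10 | C6 monotosylhydrazone of 15 | O=C1CC[C@@]2(C)C(=O)C(=NNS(=O)(=O)c4ccc(C)cc4)[C@H]3[C@](C)(O[Si](CC)(CC)CC)C[C@@H](O1)[C@@H]23
F2 | step 10 | 6-diazo-7-ketone ε-lactone | O=C1CC[C@@]2(C)C(=O)C(=[N+]=[N-])[C@H]3[C@](C)(O[Si](CC)(CC)CC)C[C@@H](O1)[C@@H]23
F3 | step 10 | ring B methyl ester ε-lactone (C6–H; C7 = CO2Me) | O=C1CC[C@@]2(C)C(C(=O)OC)[C@H]3[C@](C)(O[Si](CC)(CC)CC)C[C@@H](O1)[C@@H]23
F4 | step 10 | ring B/C β-keto allyl ester lacking the C6 oxygen | C=CCOC(=O)C1C[C@]2(C)[C@@H]3[C@H](O)C[C@@](C)(O[Si](CC)(CC)CC)[C@@H]3[C@@H]2C1=O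
F5 | step 8 | Cx oxime of 13 | ON=C1CC[C@@]2(C)C(=O)C[C@H]3[C@](C)(O[Si](CC)(CC)CC)C[C@@H]1[C@@H]23
F6 | step 8 | ε-lactam (NH between Cx and C2) | O=C1CC[C@@]2(C)C(=O)C[C@H]3[C@](C)(O[Si](CC)(CC)CC)C[C@@H](N1)[C@@H]23
F7 | step 8 | N-nitroso ε-lactam | O=C1CC[C@@]2(C)C(=O)C[C@H]3[C@](C)(O[Si](CC)(CC)CC)C[C@@H](N1N=O)[C@@H]23
F8 | step 16 | 6-O-acryloyl ester of 23 | O=C1[C@@H](OC(=O)/C(C)=C/C)C[C@]2(C)[C@@H]3[C@@H](OC(C)=O)C[C@@](C)(O[Si](CC)(CC)CC)[C@@H]3[C@]12OC(=O)C=C
F9 | step 16 | α-methylene β-hydroxy lactone (7-OH; C11=C13H2) | C/C=C(\C)C(=O)O[C@H]1C[C@]2(C)[C@@H]3[C@@H](OC(C)=O)C[C@@](C)(O[Si](CC)(CC)CC)[C@@H]3[C@@]23OC(=O)C(=C)[C@@]13O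
F10 | step 16 | 13-chloro butenolide (4-OTES) | C/C=C(\C)C(=O)O[C@H]1C[C@]2(C)[C@@H]3[C@@H](OC(C)=O)C[C@@](C)(O[Si](CC)(CC)CC)[C@@H]3[C@@]23OC(=O)C(CCl)=C13
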